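**Plan**
1. Ring letters: A and E are the outer 3,5-dihydroxyphenoxy rings (A on ring B, E on ring D); B and C are the benzene rings of the dibenzodioxin; C and D are the benzene rings of the dibenzofuran.
2. Retrosynthetic cuts, in order: the aryl ether bonds O–ring E and O–ring A; the furan C–C bond (ring C C-9 to ring D) together with the furan C–O bond (ring C O-8 to ring D); the two dioxin C–O bonds on the ring-B side.
3. Enabling feature: the two ring-D carbons of the furan (one bonded to a ring-C carbon, one to the furan oxygen) are each flanked by an oxygen-bearing carbon, these two oxygens are para to each other, and a third oxygen sits next to one of them. Ring D is therefore the reduced form of a 2,3-disubstituted 5-methoxy-1,4-benzoquinone; the two dioxin carbons of ring B show the same pattern.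
4. Forward: 2,3-dichloro-5-methoxy-1,4-benzoquinone is made once and used twice, first with a bromocatechol (O,O-annulation closes the dioxin ring; ring B arrives as a quinone), then with the ring-C phenol (C,O-annulation closes the furan ring; ring D arrives as a quinone).
5. After each annulation the quinone is reduced, the less hindered hydroxyl is silylated and the oxygen-flanked hydroxyl is arylated by Chan–Lam coupling (ring A, then ring E); BBr3 removes all protecting groups at the end.
6. The target has no stereocentre, so no stereocontrol is needed.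

Key step: step 9

Remarks
- Assumption: 1, 6 and 13 are bought; everything else is a common reagent.
- Numbering: dibenzodioxin positions follow eckol (ring B = C-1 to C-4, ring C = C-6 to C-9, O-5 and O-10). In quinone 5, C-1 is the carbonyl next to C-6–H, C-2 and C-3 carry chlorine, C-4 is the carbonyl next to C-5–OMe.
- The ring-C phenol 17 used in the key step is eckol with every hydroxyl except the 8-OH methylated; it carries five methoxy groups.

**Step 1**
Reactants: 1 5-chlorovanillin (3-chloro-4-hydroxy-5-methoxybenzaldehyde)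
Product: 2 5,6-dichlorovanillin (2,3-dichloro-4-hydroxy-5-methoxybenzaldehyde)
Conditions: SO2Cl2 (1.2 equiv), AcOH, 50 °C
Reagents that add atoms: sulfuryl chloride, O=S(=O)(Cl)Cl
Why: Electrophilic aromatic chlorination: with C-5 blocked, the methoxy group directs to its open para position C-6, while C-2 is wedged between the formyl and methoxy groups.

**Step 2**
Reactants: 2 5,6-dichlorovanillin
Product: 5 2,3-dichloro-5-methoxy-1,4-benzoquinone, via aryl formate 3 (not isolated), via hydroquinone 4 (not isolated)
Conditions: 30% H2O2, 1 M NaOH, 0 °C to rt; HCl to pH 2; then FeCl3, H2O–EtOAc, rt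
Reagents that add atoms: hydrogen peroxide, OO
Why: Dakin oxidation of the p-hydroxybenzaldehyde (aryl migration to peroxide oxygen, loss of formate) should give hydroquinone 4, which FeCl3 (trivalent iron) oxidises to the quinone in the same operation.

**Step 3**
Reactants: 6 5-bromo-2-hydroxy-3-methoxybenzaldehyde
Product: 8 5-bromo-3-methoxybenzene-1,2-diol, via aryl formate 7 (not isolated)
Conditions: 30% H2O2, 1 M NaOH, 0 °C to rt, N2; then HCl
Reagents that add atoms: hydrogen peroxide, OO
Why: Dakin oxidation of an o-hydroxybenzaldehyde, the reaction that turns o-vanillin into 3-methoxycatechol; the aryl bromide is inert to alkaline peroxide.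

**Step 4**
Reactants: 8 5-bromo-3-methoxybenzene-1,2-diol; 5 2,3-dichloro-5-methoxy-1,4-benzoquinone
Product: 10 8-bromo-3,6-dimethoxydibenzo[b,e][1,4]dioxine-1,4-dione, via aryloxychloroquinone 9 (not isolated)
Conditions: K2CO3 (2.2 equiv), DMF, 0 °C to rt, Ar; 8 added slowly to 5
Reagents that add atoms: none
Why: Twofold vinylic substitution (addition–elimination) of a catechol on a 2,3-dichloroquinone, known for catechols with 2,3-dichloro-1,4-naphthoquinone and chloranil: the more acidic, less hindered hydroxyl (next to the ring hydrogen, meta to Br and OMe) should attack C-2 of 5, the chlorine-bearing carbon β to the carbonyl that the methoxy group does not deactivate, and the second hydroxyl then closes the six-membered dioxin ring at C-3.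

**Step 5**
Reactants: 10 8-bromo-3,6-dimethoxydibenzo[b,e][1,4]dioxine-1,4-dione
Product: 12 8-bromo-3,6-dimethoxy-1-(triisopropylsilyloxy)dibenzo[b,e][1,4]dioxin-4-ol, via dioxin hydroquinone 11 (not isolated)
Conditions: Na2S2O4, THF–H2O, rt; organic phase dried under Ar; then TIPSCl (1.05 equiv), imidazole, DMF, 0 °C
Reagents that add atoms: chlorotri(propan-2-yl)silane (TIPSCl), CC(C)[Si](Cl)(C(C)C)C(C)C
Why: Dithionite reduction of the quinone, then silylation under steric control: the bulky silyl chloride should take the 1-hydroxyl, which has a free ortho CH and is the more acidic one, not the 4-hydroxyl wedged between the methoxy group and the dioxin oxygen.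

**Step 6**
Reactants: 12 8-bromo-3,6-dimethoxy-1-(triisopropylsilyloxy)dibenzo[b,e][1,4]dioxin-4-ol; 13 (3,5-dimethoxyphenyl)boronic acid
Product: 14 8-bromo-4-(3,5-dimethoxyphenoxy)-3,6-dimethoxy-1-(triisopropylsilyloxy)dibenzo[b,e][1,4]dioxine
Conditions: Cu(OAc)2 (1.5 equiv), pyridine, 4 Å MS, CH2Cl2, dry air, rt
Reagents that add atoms: none
Why: Chan–Lam coupling (divalent copper, arylboronic acid, amine base, room temperature), which arylates ortho-substituted phenols and leaves the aryl bromide and the silyl ether untouched.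

**Step 7**
Reactants: 14 8-bromo-4-(3,5-dimethoxyphenoxy)-3,6-dimethoxy-1-(triisopropylsilyloxy)dibenzo[b,e][1,4]dioxine
Product: 16 8-bromo-4-(3,5-dimethoxyphenoxy)-1,3,6-trimethoxydibenzo[b,e][1,4]dioxine, via free phenol 15 (not isolated)
Conditions: CsF, MeI, DMF, rt
Reagents that add atoms: iodomethane, CI
Why: Fluoride cleaves the aryl silyl ether and the caesium phenoxide is methylated in the same flask (Williamson ether synthesis).

**Step 8**
Reactants: 16 8-bromo-4-(3,5-dimethoxyphenoxy)-1,3,6-trimethoxydibenzo[b,e][1,4]dioxine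
Product: 17 4-(3,5-dimethoxyphenoxy)-1,3,6-trimethoxydibenzo[b,e][1,4]dioxin-8-ol
Conditions: Pd2(dba)3 (2 mol%), tBuXPhos (8 mol%), KOH, 1,4-dioxane–H2O, 100 °C; then HCl
Reagents that add atoms: potassium hydroxide, [K+].[OH-]
Why: Buchwald–Hartwig-type hydroxylation of an aryl bromide (zerovalent palladium, bulky biarylphosphine, hydroxide); the bromide is unhindered and all other groups are aryl ethers stable to hot hydroxide.

**Step 9**
Reactants: 17 4-(3,5-dimethoxyphenoxy)-1,3,6-trimethoxydibenzo[b,e][1,4]dioxin-8-ol; 5 2,3-dichloro-5-methoxy-1,4-benzoquinone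
Product: 19 ring-D quinone fused through the furan to ring C of 17 (C-9 bonded to quinone C-2 and O-8 bonded to quinone C-3), via arylchloroquinone 18 (not isolated)
Conditions: LiN(SiMe3)2 (1.0 equiv), THF–toluene, −40 °C; 5 (1.1 equiv), −40 to 0 °C; then Cs2CO3, DMF, rt
Reagents that add atoms: none
Why: The lithium phenoxide of 17 adds through its ortho carbon C-9 to C-2 of 5, the chlorine-bearing carbon β to the C-4 carbonyl (the C-1 carbonyl is a vinylogous ester of the methoxy group and the poorer acceptor); chloride leaves and the dienone tautomerises to phenol 18. With Cs2CO3 the phenoxide oxygen of 18 adds to C-3 and expels the second chloride, so the furan closes by intramolecular addition–elimination at the vinylogous acyl chloride (formally 5-endo-trig, eased by the planar conjugated framework). The closest known reaction type is the base-mediated C,O-annulation of electron-rich phenols and naphthols with 2,3-dichloro-1,4-naphthoquinone and related 2,3-dihaloquinones to furan-fused quinones. No stereocentre is formed. Three selectivities are needed: the quinone site (set by the methoxy group as described); carbon rather than oxygen attack (favoured by the tight lithium phenoxide in a weakly polar medium and by the phloroglucinol-like ring C; an O-arylated quinone would not close to a furan here); and C-9 rather than C-7 (C-9 is para to the 6-methoxy group and flanked only by the tied-back dioxin oxygen, C-7 sits between the phenoxide and a freely rotating methoxy group).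

**Step 10**
Reactants: 19 ring-D quinone
Product: 21 mono-triisopropylsilyl ether of the ring-D hydroquinone (silyl on the hydroxyl next to the ring CH; free hydroxyl between furan oxygen and methoxy group), via ring-D hydroquinone 20 (not isolated)
Conditions: Na2S2O4, THF–H2O, rt; organic phase dried under Ar; then TIPSCl (1.05 equiv), imidazole, DMF, 0 °C
Reagents that add atoms: chlorotri(propan-2-yl)silane (TIPSCl), CC(C)[Si](Cl)(C(C)C)C(C)C
Why: Dithionite reduction of the quinone, then sterically controlled silylation as in step 5: the hydroxyl with a free ortho CH should react in preference to the one flanked by the methoxy group and the furan oxygen.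

**Step 11**
Reactants: 21 mono-silyl ether of the ring-D hydroquinone; 13 (3,5-dimethoxyphenyl)boronic acid
Product: 22 21 bearing a 3,5-dimethoxyphenyl group on the formerly free ring-D oxygen (ring E in place)
Conditions: Cu(OAc)2 (1.5 equiv), pyridine, 4 Å MS, CH2Cl2, dry air, rt
Reagents that add atoms: none
Why: Chan–Lam coupling of the only free hydroxyl, as in step 6; the room-temperature, weakly basic conditions spare the silyl ether.

**Step 12**
Reactants: 22 fully protected phlorofucofuroeckol A (eight methyl ethers, one silyl ether)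
Product: 23 phlorofucofuroeckol A
Conditions: BBr3 (excess), CH2Cl2, −78 °C to rt; then H2O
Reagents that add atoms: none
Why: Lewis-acid ether cleavage: BBr3 removes the eight aryl methyl ethers and the aryl silyl ether, while the diaryl ether, dioxin and furan C–O bonds are not attacked.

**Compound list**
1 | 5-chlorovanillin (3-chloro-4-hydroxy-5-methoxybenzaldehyde) | COc1cc(C=O)cc(Cl)c1O | starting material
2 | 5,6-dichlorovanillin (2,3-dichloro-4-hydroxy-5-methoxybenzaldehyde) | COc1cc(C=O)c(Cl)c(Cl)c1O | intermediate
3 | 2,3-dichloro-4-hydroxy-5-methoxyphenyl formate | COc1cc(OC=O)c(Cl)c(Cl)c1O | intermediate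
4 | 2,3-dichloro-5-methoxybenzene-1,4-diol | COc1cc(O)c(Cl)c(Cl)c1O | intermediate
5 | 2,3-dichloro-5-methoxy-1,4-benzoquinone | COC1=CC(=O)C(Cl)=C(Cl)C1=O | intermediate
6 | 5-bromo-2-hydroxy-3-methoxybenzaldehyde | COc1cc(Br)cc(C=O)c1O | starting material
7 | 5-bromo-2-hydroxy-3-methoxyphenyl formate | COc1cc(Br)cc(OC=O)c1O | intermediate
8 | 5-bromo-3-methoxybenzene-1,2-diol | COc1cc(Br)cc(O)c1O | intermediate
9 | 2-(5-bromo-2-hydroxy-3-methoxyphenoxy)-3-chloro-5-methoxy-1,4-benzoquinone | COC1=CC(=O)C(Oc2cc(Br)cc(OC)c2O)=C(Cl)C1=O | intermediate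
10 | 8-bromo-3,6-dimethoxydibenzo[b,e][1,4]dioxine-1,4-dione | O=C1C(OC)=CC(=O)C2=C1Oc1c(OC)cc(Br)cc1O2 | intermediate
11 | 8-bromo-3,6-dimethoxydibenzo[b,e][1,4]dioxine-1,4-diol | Oc1c(OC)cc(O)c2c1Oc1c(OC)cc(Br)cc1O2 | intermediate
12 | 8-bromo-3,6-dimethoxy-1-(triisopropylsilyloxy)dibenzo[b,e][1,4]dioxin-4-ol | Oc1c(OC)cc(O[Si](C(C)C)(C(C)C)C(C)C)c2c1Oc1c(OC)cc(Br)cc1O2 | intermediate
13 | (3,5-dimethoxyphenyl)boronic acid | COc1cc(OC)cc(B(O)O)c1 | starting material
14 | 8-bromo-4-(3,5-dimethoxyphenoxy)-3,6-dimethoxy-1-(triisopropylsilyloxy)dibenzo[b,e][1,4]dioxine | COc1cc(OC)cc(Oc2c(OC)cc(O[Si](C(C)C)(C(C)C)C(C)C)c3c2Oc2c(OC)cc(Br)cc2O3)c1 | intermediate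
15 | 8-bromo-4-(3,5-dimethoxyphenoxy)-3,6-dimethoxydibenzo[b,e][1,4]dioxin-1-ol | COc1cc(OC)cc(Oc2c(OC)cc(O)c3c2Oc2c(OC)cc(Br)cc2O3)c1 | intermediate
16 | 8-bromo-4-(3,5-dimethoxyphenoxy)-1,3,6-trimethoxydibenzo[b,e][1,4]dioxine | COc1cc(OC)cc(Oc2c(OC)cc(OC)c3c2Oc2c(OC)cc(Br)cc2O3)c1 | intermediate
17 | 4-(3,5-dimethoxyphenoxy)-1,3,6-trimethoxydibenzo[b,e][1,4]dioxin-8-ol | COc1cc(OC)cc(Oc2c(OC)cc(OC)c3c2Oc2c(OC)cc(O)cc2O3)c1 | intermediate
18 | 3-chloro-2-[4-(3,5-dimethoxyphenoxy)-8-hydroxy-1,3,6-trimethoxydibenzo[b,e][1,4]dioxin-9-yl]-5-methoxy-1,4-benzoquinone | COc1cc(OC)cc(Oc2c(OC)cc(OC)c3c2Oc2c(OC)cc(O)c(C4=C(Cl)C(=O)C(OC)=CC4=O)c2O3)c1 | intermediate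
19 | furan-fused quinone: C-9 of 17 bonded to C-2 and O-8 of 17 bonded to C-3 of a 5-methoxy-1,4-benzoquinone (ring D at the quinone level; the carbonyl beside the furan oxygen is the one next to the methoxy carbon) | COc1cc(OC)cc(Oc2c(OC)cc(OC)c3c2Oc2c(OC)cc4oc5c(c4c2O3)C(=O)C=C(OC)C5=O)c1 | intermediate
20 | ring-D hydroquinone of 19 (hydroxyls at the two former carbonyl carbons) | COc1cc(OC)cc(Oc2c(OC)cc(OC)c3c2Oc2c(OC)cc4oc5c(O)c(OC)cc(O)c5c4c2O3)c1 | intermediate
21 | mono-triisopropylsilyl ether of 20 (silyl on the ring-D hydroxyl next to the ring CH; the hydroxyl between furan oxygen and methoxy group is free) | COc1cc(OC)cc(Oc2c(OC)cc(OC)c3c2Oc2c(OC)cc4oc5c(O)c(OC)cc(O[Si](C(C)C)(C(C)C)C(C)C)c5c4c2O3)c1 | intermediate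
22 | 21 with a 3,5-dimethoxyphenyl group on the formerly free ring-D oxygen (octa-O-methyl, mono-O-silyl phlorofucofuroeckol A) | COc1cc(OC)cc(Oc2c(OC)cc(OC)c3c2Oc2c(OC)cc4oc5c(Oc6cc(OC)cc(OC)c6)c(OC)cc(O[Si](C(C)C)(C(C)C)C(C)C)c5c4c2O3)c1 | intermediate
23 | phlorofucofuroeckol A | Oc1cc(O)cc(Oc2c(O)cc(O)c3c2Oc2c(O)cc4oc5c(Oc6cc(O)cc(O)c6)c(O)cc(O)c5c4c2O3)c1 | target

**Step count and risks**
Total: 12 steps. Longest linear sequence: 11 steps (steps 1, 2, 4, 5, 6, 7, 8, 9, 10, 11, 12; the branch from 6 joins at step 4).

Step 9 (most likely to fail). The phenoxide may react through oxygen instead of carbon, or through C-7 instead of C-9, and electron transfer from the electron-rich phenoxide to the quinone may consume both partners. The fallback sets out from 17 (with a quinone made from 1) and comes back to the route at 18. Compound 1 is taken through the Dakin oxidation (H2O2, NaOH), which should give, by way of 3-chloro-4-hydroxy-5-methoxyphenyl formate F1, the hydroquinone 2-chloro-6-methoxybenzene-1,4-diol F2; FeCl3 oxidises this to 2-chloro-6-methoxy-1,4-benzoquinone F3. Neutral 17 is then added to F3 in hexafluoroisopropanol without base. Under these conditions the phenol oxygen is not nucleophilic, and the only unsubstituted position of F3 that is β to the non-deactivated carbonyl is C-3, so a Friedel–Crafts-type Michael addition through C-9 should give 2-chloro-3-[4-(3,5-dimethoxyphenoxy)-8-hydroxy-1,3,6-trimethoxydibenzo[b,e][1,4]dioxin-9-yl]-6-methoxybenzene-1,4-diol F4. Ag2O oxidises F4 to the quinone 18, which Cs2CO3 closes to 19 as in step 9. Carbon–carbon bond formation and ring closure are thus separated, and the quinone offers a single leaving group.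

Step 10. The silylation may not discriminate well enough between the two hydroquinone hydroxyls, and the hydroquinone may re-oxidise before it is capped. The fallback sets out from 19 and comes back at 23. Reductive methylation (Na2S2O4; then Me2SO4, K2CO3, acetone) caps both hydroxyls of 20 and should give the octamethyl ether F5. BCl3 (CH2Cl2, low temperature) then cleaves the one methoxy group flanked by two oxygen substituents (between the furan oxygen and the neighbouring methoxy group), following the known preference for the central methoxy group of 1,2,3-trioxygenated arenes, to give the phenol F6. Chan–Lam coupling of F6 with 13 gives the nonamethyl ether F7, and BBr3 converts this into 23.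

Step 4. The two catechol oxygens may add in the opposite sense and give the regioisomeric dioxin, and redox exchange between catechol and quinone may compete. The fallback sets out from 6 and comes back at 9, which closes to 10. The phenol of 6 is protected (MOMCl, i-Pr2NEt) as 5-bromo-3-methoxy-2-(methoxymethoxy)benzaldehyde F8. Baeyer–Villiger oxidation (mCPBA) gives 5-bromo-3-methoxy-2-(methoxymethoxy)phenyl formate F9, and methanolysis (K2CO3, MeOH) gives 5-bromo-3-methoxy-2-(methoxymethoxy)phenol F10, in which only the oxygen next to the ring hydrogen is free. Vinylic substitution on 5 (K2CO3, DMF) at C-2 gives 2-[5-bromo-3-methoxy-2-(methoxymethoxy)phenoxy]-3-chloro-5-methoxy-1,4-benzoquinone F11. HCl in MeOH removes the acetal to give 9, and K2CO3 closes 9 to 10, so the order of the two C–O bonds is fixed by the protecting group.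

**Further compounds**
F1 | step 9 | 3-chloro-4-hydroxy-5-methoxyphenyl formate | COc1cc(OC=O)cc(Cl)c1O
F2 | step 9 | 2-chloro-6-methoxybenzene-1,4-diol | COc1cc(O)cc(Cl)c1O
F3 | step 9 | 2-chloro-6-methoxy-1,4-benzoquinone | COC1=CC(=O)C=C(Cl)C1=O
F4 | step 9 | 2-chloro-3-[4-(3,5-dimethoxyphenoxy)-8-hydroxy-1,3,6-trimethoxydibenzo[b,e][1,4]dioxin-9-yl]-6-methoxybenzene-1,4-diol | COc1cc(OC)cc(Oc2c(OC)cc(OC)c3c2Oc2c(OC)cc(O)c(-c4c(O)cc(OC)c(O)c4Cl)c2O3)c1
F5 | step 10 | octamethyl ether (20 with both ring-D hydroxyls methylated) | COc1cc(OC)cc(Oc2c(OC)cc(OC)c3c2Oc2c(OC)cc4oc5c(OC)c(OC)cc(OC)c5c4c2O3)c1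
F6 | step 10 | phenol (F5 lacking the methyl group on the oxygen between furan oxygen and methoxy group) | COc1cc(OC)cc(Oc2c(OC)cc(OC)c3c2Oc2c(OC)cc4oc5c(O)c(OC)cc(OC)c5c4c2O3)c1
F7 | step 10 | nonamethyl ether of phlorofucofuroeckol A | COc1cc(OC)cc(Oc2c(OC)cc(OC)c3c2Oc2c(OC)cc4oc5c(Oc6cc(OC)cc(OC)c6)c(OC)cc(OC)c5c4c2O3)c1
F8 | step 4 | 5-bromo-3-methoxy-2-(methoxymethoxy)benzaldehyde | COCOc1c(OC)cc(Br)cc1C=O
F9 | step 4 | 5-bromo-3-methoxy-2-(methoxymethoxy)phenyl formate | COCOc1c(OC)cc(Br)cc1OC=O
F10 | step 4 | 5-bromo-3-methoxy-2-(methoxymethoxy)phenol | COCOc1c(OC)cc(Br)cc1O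
F11 | step 4 | 2-[5-bromo-3-methoxy-2-(methoxymethoxy)phenoxy]-3-chloro-5-methoxy-1,4-benzoquinone | COCOc1c(OC)cc(Br)cc1OC1=C(Cl)C(=O)C(OC)=CC1=O
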